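**Strategy**

Ring A is opened across two bonds at once, C2–C3 and C5–C10 (halimane numbering; ring A = C1–C5, C10; ring B = C5–C10). This leaves an acetonyl unit (C2–C1–C10) on C9 and a 2-(methoxycarbonyl)allyl unit (C3–C4–C5) on C6, because the ester sits on C4. The key step joins them in one base-mediated α,α′-annulation of an acyclic keto allylic bromide: the C10 enolate closes ring B by SN2′ attack at C5, and the acrylate set free then takes the C2 enolate to close ring A. The precursor comes from ozonolytic opening of a cyclohexenone-derived ring that carries C8 and C9; the C1 ketone later becomes the C1=C10 alkene.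

Key step: step 15

**Remarks**

- Numbering (target skeleton): C1 alkene CH; C2, C3 ring-A CH2; C4 bears CH3 (C18) and CO2Me (C19); C5 ring-fusion CH; C6, C7 ring-B CH2; C8 bears CH3 (C17); C9 bears CH3 (C20) and the side chain; C10 ring-fusion alkene carbon; side chain C11, C12, C13 (bears CH3 = C16), C14, C15.
- Assumption: ketone 28 equilibrates to the trans ring fusion under the basic conditions of step 15; C10 becomes sp2 in step 18.
- Assumption: compounds 1, 2, 7, 14, 24 and all reagents are commercial.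

**Route**

Step 1
Reactants: 1 propanal; 2 but-3-en-2-one
Product: 3 (R)-2-methyl-5-oxohexanal
Conditions: (S)-α,α-diphenylprolinol trimethylsilyl ether (5 mol%), PhCO2H (5 mol%), neat, 4 °C
Reagents that add atoms: none
Why: Enamine-catalysed Michael addition; the bulky diaryl(silyloxy)methyl group of the (S)-catalyst shields one face of the E-enamine, so the enone should add to the other face and give the (R)-aldehyde.

Step 2
Reactants: 3 (R)-2-methyl-5-oxohexanal
Product: 4 (R)-4-methylcyclohex-2-en-1-one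
Conditions: KOH (0.1 M aq.), n-Bu4NOH (cat.), Et2O/THF, reflux
Reagents that add atoms: none
Why: Intramolecular aldol condensation (methyl-ketone enolate onto the aldehyde, then E1cB dehydration); the stereocentre ends as the γ-carbon and should survive because ring closure is faster than enolisation of the aldehyde.

Step 3
Reactants: 4 (R)-4-methylcyclohex-2-en-1-one
Product: 6 (R)-3,4-dimethylcyclohex-2-en-1-one, via silyl enol ether 5 (not isolated)
Conditions: MeMgBr, CuBr·SMe2 (5 mol%), Me3SiCl, THF, −78 °C; then Pd(OAc)2 (10 mol%), O2 (1 atm), DMSO, rt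
Reagents that add atoms: methylmagnesium bromide, C[Mg]Br
Why: Copper-catalysed conjugate addition with silyl trapping, then Saegusa–Ito dehydrogenation of 5, re-forms the enone with the new methyl on the β-carbon; the existing stereocentre is not touched and the transient one becomes sp2.

Step 4
Reactants: 7 methyl (S)-2,2-dimethyl-1,3-dioxolane-4-carboxylate
Product: 8 (S)-N-methoxy-N,2,2-trimethyl-1,3-dioxolane-4-carboxamide
Conditions: MeNH(OMe)·HCl, i-PrMgCl, THF, −20 °C
Reagents that add atoms: N,O-dimethylhydroxylamine hydrochloride, CNOC.Cl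
Why: Aminolysis of the ester by the chloromagnesium amide gives the Weinreb amide at low temperature without epimerising the α-alkoxy stereocentre.

Step 5
Reactants: 8 (S)-N-methoxy-N,2,2-trimethyl-1,3-dioxolane-4-carboxamide
Product: 9 1-[(4S)-2,2-dimethyl-1,3-dioxolan-4-yl]prop-2-en-1-one
Conditions: CH2=CHMgBr, THF, −78 → 0 °C; inverse quench into cold 1 M HCl
Reagents that add atoms: vinylmagnesium bromide, C=C[Mg]Br
Why: Weinreb ketone synthesis; the chelated tetrahedral adduct survives until the acidic quench, so the Grignard reagent adds once and the liberated amine cannot add to the enone.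

Step 6
Reactants: 9 1-[(4S)-2,2-dimethyl-1,3-dioxolan-4-yl]prop-2-en-1-one
Product: 11 triethyl{[(2R)-2-[(4S)-2,2-dimethyl-1,3-dioxolan-4-yl]but-3-en-2-yl]oxy}silane, via tertiary alkoxide 10 (not isolated)
Conditions: MeMgBr, Et2O, −78 °C; then Et3SiOTf, −78 → 0 °C
Reagents that add atoms: methylmagnesium bromide, C[Mg]Br; triethylsilyl trifluoromethanesulfonate, CC[Si](CC)(CC)OS(=O)(=O)C(F)(F)F
Why: 1,2-Addition of the Grignard reagent under α-chelation control (magnesium bridges the ketone oxygen and the ring oxygen on the stereocentre, methyl enters from the face of that carbon's hydrogen) should set the (R)-carbinol C13, which is silylated in the same flask.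

Step 7
Reactants: 11 triethyl{[(2R)-2-[(4S)-2,2-dimethyl-1,3-dioxolan-4-yl]but-3-en-2-yl]oxy}silane
Product: 13 triethyl{[(2R)-2-[(4S)-2,2-dimethyl-1,3-dioxolan-4-yl]-4-iodobutan-2-yl]oxy}silane, via alkylborane 12 (not isolated)
Conditions: 9-BBN, THF, 0 °C → rt; then I2, NaOMe, MeOH, 0 °C
Reagents that add atoms: iodine, II
Why: Anti-Markovnikov hydroboration of the monosubstituted alkene, then base-induced iodinolysis of the primary B–C bond, gives the primary iodide; no stereocentre is affected.

Step 8
Reactants: 14 (methoxymethyl)diphenylphosphine oxide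
Product: 15 (1-methoxyethyl)diphenylphosphine oxide
Conditions: n-BuLi, THF, −78 °C; MeI, −78 °C → rt
Reagents that add atoms: iodomethane, CI
Why: α-Lithiation of the phosphine oxide and C-methylation give the homologated Horner–Wittig reagent.

Step 9
Reactants: 13 triethyl{[(2R)-2-[(4S)-2,2-dimethyl-1,3-dioxolan-4-yl]-4-iodobutan-2-yl]oxy}silane; 6 (R)-3,4-dimethylcyclohex-2-en-1-one
Product: 17 side-chain silyl enol ether (3S,4R), via Grignard reagent 16 (not isolated)
Conditions: 13, Mg, THF, rt; then CuBr·SMe2 (10 mol%), Me3SiCl, HMPA, 6, THF, −78 → −40 °C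
Reagents that add atoms: chlorotrimethylsilane, C[Si](C)(C)Cl
Why: Silyl-chloride-accelerated copper-catalysed conjugate addition builds the quaternary C9; attack anti to the C8 methyl of the enone half-chair places the side chain trans to that methyl (the two methyls cis), and the enolate is trapped regiospecifically as the C5–C10 silyl enol ether.

Step 10
Reactants: 17 side-chain silyl enol ether (3S,4R)
Product: 19 methyl (4R,5S,8R)-8-[(4S)-2,2-dimethyl-1,3-dioxolan-4-yl]-5-formyl-4,5-dimethyl-8-(triethylsilyloxy)nonanoate, via aldehyde acid 18 (not isolated)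
Conditions: O3, CH2Cl2/MeOH, −78 °C; Me2S, −78 °C → rt; then Me3SiCHN2, PhMe/MeOH, 0 °C
Reagents that add atoms: ozone, [O-][O+]=O; (trimethylsilyl)diazomethane, C[Si](C)(C)C=[N+]=[N-]
Why: Ozonolysis of the electron-rich silyl enol ether cleaves the ring bond C5–C10 into the C10 aldehyde and the C5 carboxylic acid, which the diazoalkane esterifies; C9 is quaternary, so no centre can epimerise.

Step 11
Reactants: 19 methyl (4R,5S,8R)-8-[(4S)-2,2-dimethyl-1,3-dioxolan-4-yl]-5-formyl-4,5-dimethyl-8-(triethylsilyloxy)nonanoate; 15 (1-methoxyethyl)diphenylphosphine oxide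
Product: 21 methyl enol ether ester (E/Z mixture), via hydroxy phosphine oxide adduct 20 (not isolated)
Conditions: 15, LiN(i-Pr)2, THF, −78 °C; 19; then KOt-Bu, −78 °C → rt
Reagents that add atoms: none
Why: Horner–Wittig olefination; the lithiated α-methoxy phosphine oxide adds to the non-enolisable aldehyde faster than to the ester, and potassium exchange triggers syn-elimination of diphenylphosphinate from 20 to give the methyl enol ether, a masked methyl ketone whose alkene geometry is irrelevant.

Step 12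
Reactants: 21 methyl enol ether ester (E/Z mixture)
Product: 23 (4R,5R,8R)-8-[(4S)-2,2-dimethyl-1,3-dioxolan-4-yl]-4,5-dimethyl-5-(2-oxopropyl)-8-(triethylsilyloxy)nonanal, via enol ether aldehyde 22 (not isolated)
Conditions: i-Bu2AlH (1.1 equiv), CH2Cl2, −78 °C; MeOH, aq. KNaC4H4O6; then (CO2H)2 (cat.), wet SiO2, CH2Cl2, rt
Reagents that add atoms: water, O
Why: Partial reduction of the methyl ester through the aluminium hemiacetal that is stable at −78 °C, then mild acid hydrolysis of the enol ether, unveils aldehyde and methyl ketone without cleaving the silyl ether or the acetonide.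

Step 13
Reactants: 23 (4R,5R,8R)-8-[(4S)-2,2-dimethyl-1,3-dioxolan-4-yl]-4,5-dimethyl-5-(2-oxopropyl)-8-(triethylsilyloxy)nonanal; 24 methyl acrylate
Product: 25 Morita–Baylis–Hillman alcohol (C5 epimers)
Conditions: DABCO (1 equiv), methyl acrylate (5 equiv), MeOH (cat.), rt
Reagents that add atoms: none
Why: Morita–Baylis–Hillman reaction; the DABCO–acrylate zwitterion adds to the unhindered aldehyde (the ketone is inert) and β-elimination releases the amine; the carbinol configuration is lost in step 15.

Step 14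
Reactants: 25 Morita–Baylis–Hillman alcohol (C5 epimers)
Product: 26 methyl (2Z,6R,7R,10R)-2-(bromomethyl)-10-[(4S)-2,2-dimethyl-1,3-dioxolan-4-yl]-6,7-dimethyl-7-(2-oxopropyl)-10-(triethylsilyloxy)undec-2-enoate
Conditions: NBS, Me2S, CH2Cl2, 0 °C → rt
Reagents that add atoms: N-bromosuccinimide, O=C1CCC(=O)N1Br
Why: The bromodimethylsulfonium reagent activates the allylic alcohol and bromide enters with allylic transposition (SN2′) to give the thermodynamically preferred (Z)-2-(bromomethyl)enoate.

Step 15
Reactants: 26 methyl (2Z,6R,7R,10R)-2-(bromomethyl)-10-[(4S)-2,2-dimethyl-1,3-dioxolan-4-yl]-6,7-dimethyl-7-(2-oxopropyl)-10-(triethylsilyloxy)undec-2-enoate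
Product: 28 trans-fused 1-oxo decalin ester (C4 epimers), via monocyclic methylene ester 27 (not isolated)
Conditions: KOt-Bu (2.2 equiv), THF/t-BuOH (10:1), 0.005 M, −20 °C → rt; aq. NH4Cl
Reagents that add atoms: none
Why: The base forms the ketone enolates reversibly; the C10 enolate attacks C5 of the (Z)-2-(bromomethyl)enoate in an SN2′ displacement that expels bromide, closes ring B and unmasks an α-methylene ester (27), whose acrylate then accepts the methyl-ketone (C2) enolate at C3 in a Michael addition that closes ring A, the ester enolate being protonated by t-BuOH. The closest known reaction type is the α,α′-annulation of ketone enolates or enamines with 2-(bromomethyl)acrylates, run here intramolecularly. Ring B closes in the 6-exo-trig mode and ring A in the 6-endo-trig mode. The new C5 stereocentre is set in the first closure by a chair transition state in which the C9 side chain, the C8 methyl and the acceptor arm are equatorial and only the C9 methyl is axial, which should place H-5 cis to the C9 methyl (5R); C10 and C4 are epimerisable and should settle trans-fused and equatorial, and both are reset later. The step needs C10-over-C2 regioselectivity in the first alkylation, which ring size secures (attack from C2 would form an eight- or ten-membered ring), and it needs ring closure to outrun intermolecular alkylation and base-induced 1,4-elimination of HBr, for which high dilution and low temperature are used.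

Step 16
Reactants: 28 trans-fused 1-oxo decalin ester (C4 epimers)
Product: 29 axial 1-hydroxy ester (1S)
Conditions: NaBH4, MeOH/THF, 0 °C
Reagents that add atoms: none
Why: Hydride reduction; attack on the C1 ketone from the face opposite the axial C9 methyl (as with 11-oxo steroids) should give the axial 1-alcohol cis to H-5, and the ester is inert to NaBH4.

Step 17
Reactants: 29 axial 1-hydroxy ester (1S)
Product: 30 C4-methylated hydroxy ester (1S,4S)
Conditions: LiN(i-Pr)2 (2.5 equiv), THF/DMPU, −78 → −20 °C; MeI; aq. NH4Cl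
Reagents that add atoms: iodomethane, CI
Why: Ester enolate alkylation with the C1 alkoxide as spectator; in the trans-decalin the electrophile should enter equatorially, away from the axial hydrogens on C2 and C10, giving the equatorial C18 methyl cis to H-5 and the axial ester (4S).

Step 18
Reactants: 30 C4-methylated hydroxy ester (1S,4S)
Product: 31 protected 1(10)-alkene ester
Conditions: Ph2S[OC(CF3)2Ph]2 (Martin sulfurane), CH2Cl2, rt
Reagents that add atoms: none
Why: E2 dehydration through the alkoxysulfonium of the axial 1-alcohol; the axial tertiary H-10 is anti-periplanar, and its loss gives the more substituted C1=C10 alkene and relieves the 1,3-diaxial strain with the C9 methyl (11β-hydroxy steroids give the 9(11)-alkene in the same way).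

Step 19
Reactants: 31 protected 1(10)-alkene ester
Product: 32 13,14,15-triol
Conditions: TsOH·H2O (10 mol%), MeOH, rt
Reagents that add atoms: none
Why: Acid-catalysed methanolysis removes the triethylsilyl ether and exchanges the acetonide, releasing the triol without touching the alkene, the ester or any stereocentre.

Step 20
Reactants: 32 13,14,15-triol
Product: 33 target CNP0238486.2
Conditions: Ac2O, pyridine, rt
Reagents that add atoms: acetic anhydride, CC(=O)OC(C)=O
Why: Acetylation; the primary C15 and secondary C14 hydroxyls are esterified, while the hindered tertiary C13 hydroxyl should not react without an acyl-transfer catalyst.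

**Compound list**

1 | propanal | CCC=O | starting material
2 | but-3-en-2-one (methyl vinyl ketone) | CC(=O)C=C | starting material
3 | (R)-2-methyl-5-oxohexanal | CC(=O)CC[C@@H](C)C=O | intermediate
4 | (R)-4-methylcyclohex-2-en-1-one | O=C1CC[C@@H](C)C=C1 | intermediate
5 | trimethyl{[(3S,4R)-3,4-dimethylcyclohex-1-en-1-yl]oxy}silane | C[Si](C)(C)OC1=C[C@@H](C)[C@H](C)CC1 | intermediate
6 | (R)-3,4-dimethylcyclohex-2-en-1-one | O=C1CC[C@@H](C)C(C)=C1 | intermediate
7 | methyl (S)-2,2-dimethyl-1,3-dioxolane-4-carboxylate | COC(=O)[C@H]1OC(C)(C)OC1 | starting material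
8 | (S)-N-methoxy-N,2,2-trimethyl-1,3-dioxolane-4-carboxamide | CON(C)C(=O)[C@H]1OC(C)(C)OC1 | intermediate
9 | 1-[(4S)-2,2-dimethyl-1,3-dioxolan-4-yl]prop-2-en-1-one | C=CC(=O)[C@H]1OC(C)(C)OC1 | intermediate
10 | (2R)-2-[(4S)-2,2-dimethyl-1,3-dioxolan-4-yl]but-3-en-2-ol, formed as its bromomagnesium alkoxide | C=C[C@@](C)(O)[C@H]1OC(C)(C)OC1 | intermediate
11 | triethyl{[(2R)-2-[(4S)-2,2-dimethyl-1,3-dioxolan-4-yl]but-3-en-2-yl]oxy}silane | C=C[C@@](C)(O[Si](CC)(CC)CC)[C@H]1OC(C)(C)OC1 | intermediate
12 | 9-{(3R)-3-[(4S)-2,2-dimethyl-1,3-dioxolan-4-yl]-3-(triethylsilyloxy)butyl}-9-borabicyclo[3.3.1]nonane | B1(CC[C@@](C)(O[Si](CC)(CC)CC)[C@H]2OC(C)(C)OC2)C2CCCC1CCC2 | intermediate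
13 | triethyl{[(2R)-2-[(4S)-2,2-dimethyl-1,3-dioxolan-4-yl]-4-iodobutan-2-yl]oxy}silane | ICC[C@@](C)(O[Si](CC)(CC)CC)[C@H]1OC(C)(C)OC1 | intermediate
14 | (methoxymethyl)diphenylphosphine oxide | COCP(=O)(c1ccccc1)c1ccccc1 | starting material
15 | (1-methoxyethyl)diphenylphosphine oxide (racemic) | COC(C)P(=O)(c1ccccc1)c1ccccc1 | intermediate
16 | {(3R)-3-[(4S)-2,2-dimethyl-1,3-dioxolan-4-yl]-3-(triethylsilyloxy)butyl}magnesium iodide | I[Mg]CC[C@@](C)(O[Si](CC)(CC)CC)[C@H]1OC(C)(C)OC1 | intermediate
17 | trimethyl{[(3S,4R)-3-{(3R)-3-[(4S)-2,2-dimethyl-1,3-dioxolan-4-yl]-3-(triethylsilyloxy)butyl}-3,4-dimethylcyclohex-1-en-1-yl]oxy}silane (side chain trans to the C4 methyl) | C[Si](C)(C)OC1=C[C@@](C)(CC[C@@](C)(O[Si](CC)(CC)CC)[C@H]2OC(C)(C)OC2)[C@H](C)CC1 | intermediate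
18 | (4R,5S,8R)-8-[(4S)-2,2-dimethyl-1,3-dioxolan-4-yl]-5-formyl-4,5-dimethyl-8-(triethylsilyloxy)nonanoic acid | O=C[C@@](C)(CC[C@@](C)(O[Si](CC)(CC)CC)[C@H]1OC(C)(C)OC1)[C@H](C)CCC(=O)O | intermediate
19 | methyl (4R,5S,8R)-8-[(4S)-2,2-dimethyl-1,3-dioxolan-4-yl]-5-formyl-4,5-dimethyl-8-(triethylsilyloxy)nonanoate | O=C[C@@](C)(CC[C@@](C)(O[Si](CC)(CC)CC)[C@H]1OC(C)(C)OC1)[C@H](C)CCC(=O)OC | intermediate
20 | methyl (4R,8R)-8-[(4S)-2,2-dimethyl-1,3-dioxolan-4-yl]-5-[2-(diphenylphosphoryl)-1-hydroxy-2-methoxypropyl]-4,5-dimethyl-8-(triethylsilyloxy)nonanoate (C5 as in 19; mixture at the two new centres; formed as its alkoxide) | COC(C)(C(O)[C@@](C)(CC[C@@](C)(O[Si](CC)(CC)CC)[C@H]1OC(C)(C)OC1)[C@H](C)CCC(=O)OC)P(=O)(c1ccccc1)c1ccccc1 | intermediate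
21 | methyl (4R,5S,8R)-8-[(4S)-2,2-dimethyl-1,3-dioxolan-4-yl]-5-(2-methoxyprop-1-en-1-yl)-4,5-dimethyl-8-(triethylsilyloxy)nonanoate (E/Z mixture, alkene geometry not specified) | COC(C)=C[C@@](C)(CC[C@@](C)(O[Si](CC)(CC)CC)[C@H]1OC(C)(C)OC1)[C@H](C)CCC(=O)OC | intermediate
22 | (4R,5S,8R)-8-[(4S)-2,2-dimethyl-1,3-dioxolan-4-yl]-5-(2-methoxyprop-1-en-1-yl)-4,5-dimethyl-8-(triethylsilyloxy)nonanal (E/Z mixture) | COC(C)=C[C@@](C)(CC[C@@](C)(O[Si](CC)(CC)CC)[C@H]1OC(C)(C)OC1)[C@H](C)CCC=O | intermediate
23 | (4R,5R,8R)-8-[(4S)-2,2-dimethyl-1,3-dioxolan-4-yl]-4,5-dimethyl-5-(2-oxopropyl)-8-(triethylsilyloxy)nonanal | CC(=O)C[C@@](C)(CC[C@@](C)(O[Si](CC)(CC)CC)[C@H]1OC(C)(C)OC1)[C@H](C)CCC=O | intermediate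
24 | methyl acrylate | C=CC(=O)OC | starting material
25 | methyl (6R,7R,10R)-10-[(4S)-2,2-dimethyl-1,3-dioxolan-4-yl]-3-hydroxy-6,7-dimethyl-2-methylidene-7-(2-oxopropyl)-10-(triethylsilyloxy)undecanoate (C3 epimers = C5 of the skeleton) | CC(=O)C[C@@](C)(CC[C@@](C)(O[Si](CC)(CC)CC)[C@H]1OC(C)(C)OC1)[C@H](C)CCC(O)C(=C)C(=O)OC | intermediate
26 | methyl (2Z,6R,7R,10R)-2-(bromomethyl)-10-[(4S)-2,2-dimethyl-1,3-dioxolan-4-yl]-6,7-dimethyl-7-(2-oxopropyl)-10-(triethylsilyloxy)undec-2-enoate | CC(=O)C[C@@](C)(CC[C@@](C)(O[Si](CC)(CC)CC)[C@H]1OC(C)(C)OC1)[C@H](C)CC/C=C(\CBr)C(=O)OC | intermediate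
27 | methyl 2-[(1R,3S,4R)-2-acetyl-3-{(3R)-3-[(4S)-2,2-dimethyl-1,3-dioxolan-4-yl]-3-(triethylsilyloxy)butyl}-3,4-dimethylcyclohexyl]prop-2-enoate (C2 epimers = C10 of the skeleton) | CC(=O)C1[C@H](C(=C)C(=O)OC)CC[C@@H](C)[C@]1(C)CC[C@@](C)(O[Si](CC)(CC)CC)[C@H]2OC(C)(C)OC2 | intermediate
28 | methyl (5R,8R,9S,10S,13R,14S)-14,15-(isopropylidenedioxy)-1-oxo-13-(triethylsilyloxy)-18-norhalimane-19-oate (trans-fused, H-5 cis to the C9 methyl, C4 epimers) | COC(=O)C1CCC(=O)[C@H]2[C@H]1CC[C@@H](C)[C@]2(C)CC[C@@](C)(O[Si](CC)(CC)CC)[C@H]3OC(C)(C)OC3 | intermediate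
29 | methyl (1S,5R,8R,9S,10S,13R,14S)-1-hydroxy-14,15-(isopropylidenedioxy)-13-(triethylsilyloxy)-18-norhalimane-19-oate (axial 1-OH cis to H-5, C4 epimers) | COC(=O)C1CC[C@H](O)[C@H]2[C@H]1CC[C@@H](C)[C@]2(C)CC[C@@](C)(O[Si](CC)(CC)CC)[C@H]3OC(C)(C)OC3 | intermediate
30 | methyl (1S,4S,5R,8R,9S,10S,13R,14S)-1-hydroxy-14,15-(isopropylidenedioxy)-13-(triethylsilyloxy)halimane-19-oate | COC(=O)[C@@]1(C)CC[C@H](O)[C@H]2[C@H]1CC[C@@H](C)[C@]2(C)CC[C@@](C)(O[Si](CC)(CC)CC)[C@H]3OC(C)(C)OC3 | intermediate
31 | methyl (4S,5R,8R,9S,13R,14S)-14,15-(isopropylidenedioxy)-13-(triethylsilyloxy)halim-1(10)-en-19-oate | COC(=O)[C@@]1(C)CCC=C2[C@H]1CC[C@@H](C)[C@]2(C)CC[C@@](C)(O[Si](CC)(CC)CC)[C@H]3OC(C)(C)OC3 | intermediate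
32 | methyl (4S,5R,8R,9S,13R,14S)-13,14,15-trihydroxyhalim-1(10)-en-19-oate | COC(=O)[C@@]1(C)CCC=C2[C@H]1CC[C@@H](C)[C@]2(C)CC[C@@](C)(O)[C@H](CO)O | intermediate
33 | methyl (4S,5R,8R,9S,13R,14S)-14,15-diacetoxy-13-hydroxyhalim-1(10)-en-19-oate (CNP0238486.2) | COC(=O)[C@@]1(C)CCC=C2[C@H]1CC[C@@H](C)[C@]2(C)CC[C@@](C)(O)[C@H](COC(C)=O)OC(C)=O | target

**Step count and risks**

Total step count: 20 (steps 1–20).
Longest linear sequence: 16 steps (from 7 through steps 4–7 and 9–20). The enone branch (steps 1–3) joins at step 9 and the reagent branch (step 8) at step 11.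

Three steps most likely to fail:

1. Step 15 (key bicyclisation). What may go wrong: base-induced 1,4-elimination of HBr to a dienoate, intermolecular alkylation outrunning the first ring closure, or insufficient facial selectivity at C5. Fallback: the two bonds are made in two separate, milder operations. The route is left at alcohol 25. Acetylation (Ac2O, DMAP, pyridine) should give the Morita–Baylis–Hillman acetate F1. Pd(PPh3)4 (5 mol%) and pyrrolidine (30 mol%) in DMSO at rt should ionise the allylic acetate and let the C10 enamine of the methyl ketone attack the π-allyl terminus C5 (six-membered ring favoured over the eight-membered alternative), giving methylene ester 27, which is now isolated. NaOMe in MeOH then brings about the 6-endo Michael closure, and the fallback returns to the route at 28.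

2. Step 18 (dehydration). What may go wrong: loss of regiocontrol in the elimination (removal of H-2 instead of H-10) or substitution at C1. Fallback: the alkene is made by reduction of an enol triflate, replacing steps 16–18. The route is left at ketone 28. Tf2O with 2,6-di-tert-butyl-4-methylpyridine in CH2Cl2 should give the more substituted enol triflate F2 (C1=C10). Pd(OAc)2/PPh3 with n-Bu3N and HCO2H in DMF at 60 °C should replace the triflate by hydrogen to give alkene ester F3. LiN(i-Pr)2 and then MeI methylate C4, where the equatorial preference would have to be confirmed, and the fallback returns to the route at 31.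

3. Step 11 (Horner–Wittig olefination). What may go wrong: slow or reversible addition of the bulky phosphine oxide anion to the α-quaternary aldehyde, or competing attack on the ester. Fallback: the acetonyl group is built by Wittig olefination and Wacker oxidation. The route is left at aldehyde ester 19. Ph3P=CHCH3 (from EtPPh3Br and KN(SiMe3)2 in THF) should give the (Z)-propenyl ester F4. i-Bu2AlH at −78 °C gives aldehyde F5. PdCl2 (cat.), CuCl and O2 in DMF/H2O should place the ketone oxygen on the alkene carbon remote from the quaternary C9, and the fallback returns to the route at 23.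

**Further compounds**

F1 | step 15 | methyl (6R,7R,10R)-3-acetoxy-10-[(4S)-2,2-dimethyl-1,3-dioxolan-4-yl]-6,7-dimethyl-2-methylidene-7-(2-oxopropyl)-10-(triethylsilyloxy)undecanoate (C3 epimers) | CC(=O)C[C@@](C)(CC[C@@](C)(O[Si](CC)(CC)CC)[C@H]1OC(C)(C)OC1)[C@H](C)CCC(OC(C)=O)C(=C)C(=O)OC
F2 | step 18 | methyl (5S,8R,9S,13R,14S)-14,15-(isopropylidenedioxy)-1-(trifluoromethylsulfonyloxy)-13-(triethylsilyloxy)-18-norhalim-1(10)-en-19-oate (C4 epimers) | COC(=O)C1CCC(OS(=O)(=O)C(F)(F)F)=C2[C@H]1CC[C@@H](C)[C@]2(C)CC[C@@](C)(O[Si](CC)(CC)CC)[C@H]3OC(C)(C)OC3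
F3 | step 18 | methyl (5S,8R,9S,13R,14S)-14,15-(isopropylidenedioxy)-13-(triethylsilyloxy)-18-norhalim-1(10)-en-19-oate (C4 epimers) | COC(=O)C1CCC=C2[C@H]1CC[C@@H](C)[C@]2(C)CC[C@@](C)(O[Si](CC)(CC)CC)[C@H]3OC(C)(C)OC3
F4 | step 11 | methyl (4R,5S,8R)-8-[(4S)-2,2-dimethyl-1,3-dioxolan-4-yl]-4,5-dimethyl-5-[(1Z)-prop-1-en-1-yl]-8-(triethylsilyloxy)nonanoate | C/C=C\[C@@](C)(CC[C@@](C)(O[Si](CC)(CC)CC)[C@H]1OC(C)(C)OC1)[C@H](C)CCC(=O)OC
F5 | step 11 | (4R,5S,8R)-8-[(4S)-2,2-dimethyl-1,3-dioxolan-4-yl]-4,5-dimethyl-5-[(1Z)-prop-1-en-1-yl]-8-(triethylsilyloxy)nonanal | C/C=C\[C@@](C)(CC[C@@](C)(O[Si](CC)(CC)CC)[C@H]1OC(C)(C)OC1)[C@H](C)CCC=O
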